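Early on, the north-east run has D at 0.9% and L at 8.4% after 2.00 min, so the dose of 0.0500 min⁻¹ (as a fraction of the charge) stands so far more as free monomer than as chains.

| setting | north-east | west | flask |
|---|---|---|---|
| L | 0.50 M (fed, over 20 min) | 0.50 M (fed, over 20 min) | 0.50 M (fed, over 20 min) |
| E | 0.15 M | 0.075 M | 0.150 M |
| J | 24 mM | 24 mM | 24 mM |
| remark | the very flask that is asked about, followed so far; the fed solution adds 0.25 times the starting volume | run made earlier; the fed solution adds 0.25 times the starting volume | the fed solution adds 0.25 times the starting volume |
| time |  |  | 20 min |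

| run | time / min | D / % | L / % |
|---|---|---|---|
| north-east | 0.667 | 0 | 3.3 |
| north-east | 1.00 | 0.1 | 5.2 |
| north-east | 2.00 | 0.9 | 8.4 |
| north-east | 3.00 | 2.6 | 12.3 |
| north-east | 5.00 | 7.5 | 18.5 |
| north-east | 8.00 | 14.8 | 25.2 |
| west | 0.500 | 0 | 2.3 |
| west | 1.50 | 0 | 6.1 |
| west | 3.00 | 2.0 | 12.7 |
| west | 4.00 | 4.9 | 15.1 |
| west | 6.00 | 9.5 | 20.3 |
| west | 8.00 | 15.9 | 24.5 |

(standard deviation of a reading: 0.5 percentage points)

- average number of monomer units in a chain (chains begun, living or dead) at 20 min
- part of the L that has reacted at 20 min

- charges are per starting volume, the dose included; the dosed solution carries all of it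
- the average divides the monomer in chains by the number of chains begun, living and dead together
- the numbers in the tables scatter by 0.5 percentage points (one standard deviation)
- the earlier runs do not show the number of chains; that part of a forecast is a guess
- percentages count the whole charge, also what has not yet gone in

Work with what is left, not with what is made. Between 3.00 min and 8.00 min, D gains 12 percentage points while L averages 18.8%. That gives 0.130 min⁻¹, the share of free L that turns into D per minute, a pseudo-first-order constant read with the scatter of the readings. If that share holds, dose in equals loss out at a ceiling of 38.4% of the charge, and the gap to that ceiling shrinks exponentially. From 10.0% dosed at 2.00 min, the part of the gap left at 20 min is 9.61%, so I reckon [L] at 35.7% and c at 64.3%. The chains are a guess: with one chain per J, dp is 13.4.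

Your forecast, c of 62% and dp of 4.5, is lower than mine on both counts, and of E it says: “It most likely acts as a transfer agent, affecting chain number rather than rate”.

The flask gives c of 60.5% and dp of 12.6.

    L + J → G + D (k = 0.0860 M⁻¹ s⁻¹)
    L + G → D + G, rate k2*[G]*[L] (k = 0.100 M⁻¹ s⁻¹)
    G + E → X (k = 7.90 × 10⁻⁴ M⁻¹ s⁻¹)

In this flask, L stands at 39.5% where I reckoned 35.7%. Now take the neighbouring flask with 0.0096 M of J. If the constant read in the north-east run scales with J, it becomes 0.0521 min⁻¹, with a ceiling of 96.1%, and from the same start I reckon [L] of 62.3% and, with one chain per J, dp of 19.6. That flask holds [G] at 0.00694 M against 0.0174 M here, and it reads 65.4% of L and dp of 18.0.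

The data are calculated with made-up constants, and the scatter is random.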